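All constants are invented.

An easy step starts it: one electrophile meets one nucleophile, giving one product and one acid set free, and I want the part of the electrophile that has reacted in each flask.

    electrophile + nucleophile → acid set free + product (k1 = 0.0359 M⁻¹ s⁻¹)
    nucleophile + acid set free ⇌ protonated nucleophile, settled at all times (K2 = 21500 M⁻¹)
    electrophile + acid set free ⇌ idle adduct, settled at all times (K3 = 9490 M⁻¹)
    nucleophile ⇌ dormant form (K4 = 0.65, k4 = 0.00245 s⁻¹)

the same everywhere: electrophile 0.011 M; time 1.5 h
- south: nucleophile 1.20 equiv
- west: nucleophile 1.80 equiv
- north: nucleophile 2.70 equiv

1. part of the electrophile that has reacted at the end, south
2. part of the electrophile that has reacted at the end, west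
3. part of the electrophile that has reacted at the end, north
4. what raising the equivalents of nucleophile from its lowest to its highest value here does to the part of the electrophile that has reacted (changes below 5 percentage points count as none) (no change / it falls / it rises)

- amounts and yields of acid set free count idle adduct too
- what has gone from electrophile into another species counts as reacted, even if it can come back
- run time (south): 1.5 h

At the bench I count half-lives. The dormant form balances with a relaxation half-life of 1.86 min, so in south I divide the charged nucleophile by 1.65, which leaves 0.00800 M free. Holding that level makes the first step pseudo-first-order, with an electrophile half-life of 0.670 h, far longer than the relaxation, so the balance may be assumed from the outset. The number of half-lives in the run, run time over that half-life, is 2.24 in south, which means 78.8 % reacted. The same count gives 3.36 and 90.3 % in west, then 5.03 and 96.9 % in north.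

The border lies in the acid. In south at the start, its binding term on electrophile is 100 and on nucleophile 280 by the charge, or 172 on the free part, all far above one, so the acid is caught, and 62.2 % of it goes to nucleophile. Each product then costs 1.62 nucleophile, and the south charge covers 0.740 of that cost per electrophile, which is below one. I expect the free nucleophile to fall well below that level, so I hold my percentages as high marks, though idle adduct counts as reacted and pulls the other way. I still expect a rise.

The forecast says 68 % (65 % to 71 %) for south, 78 % (75 % to 81 %) for west and 87 % (85 % to 90 %) for north, lower than my south figure, and that it rises. Its ground: “The acid binds fast, so I used a quasi-equilibrium treatment.”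

The flasks give 68.3 %, 77.9 % and 87.4 % for south, west and north, so it rises, by 19 percentage points. In south the first step had done half of its turnover by 0.345 h, and at 0.345 h the electrophile half-life by that step already stood at 1.0 h, longer than the counted 0.670 h. At 1.50 h south held 19.6 % of its nucleophile free, 0.00340 M protonated nucleophile, and 18.4 % of its electrophile as idle adduct beside 49.8 % product. The neighbour at 0.0066 M electrophile counts 1.34 half-lives, or 60.5 %, and reaches 56.4 %.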